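Thursday's run was charged as Friday's flask is, with 0.500 M of starting material and 0.500 M of partner, but its readings stop at 17 min, so the question for 34 min is how Thursday's curve goes on.

| flask | starting material | partner | time |
|---|---|---|---|
| Thursday's | 0.500 M | 0.500 M |  |
| Tuesday's | 0.200 M | 0.200 M |  |
| Monday's | 0.500 M | 1.00 M |  |
| Sunday's | 1.50 M | 0.500 M |  |
| Friday's | 0.500 M | 0.500 M | 34 min |

| run | time / min | [product] / M |
|---|---|---|
| Thursday's run | 2.4 | 0.031 |
| Thursday's run | 4.9 | 0.050 |
| Thursday's run | 7.3 | 0.112 |
| Thursday's run | 9.7 | 0.168 |
| Thursday's run | 12 | 0.233 |
| Thursday's run | 15 | 0.300 |
| Thursday's run | 17 | 0.343 |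
| Tuesday's run | 2.4 | 0 |
| Tuesday's run | 4.9 | 0 |
| Tuesday's run | 7.3 | 0.009 |
| Tuesday's run | 9.7 | 0.011 |
| Tuesday's run | 12 | 0.005 |
| Tuesday's run | 15 | 0.004 |
| Tuesday's run | 17 | 0.015 |
| Monday's run | 2.4 | 0.096 |
| Monday's run | 4.9 | 0.313 |
| Monday's run | 7.3 | 0.453 |
| Monday's run | 9.7 | 0.502 |
| Monday's run | 12 | 0.506 |
| Monday's run | 15 | 0.496 |
| Monday's run | 17 | 0.502 |
| Sunday's run | 2.4 | 0.039 |
| Sunday's run | 4.9 | 0.163 |
| Sunday's run | 7.3 | 0.294 |
| Sunday's run | 9.7 | 0.420 |
| Sunday's run | 12 | 0.456 |
| Sunday's run | 15 | 0.488 |
| Sunday's run | 17 | 0.488 |

(scatter of a reading: 0.007 M)

- Overall: starting material + partner -> product.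
- Constant volume, constant temperature.
- What is held in complexes is read along with the free species.
- "The second partner" is partner.
- An order is taken over about fifteen percent of the charge, up and down.

1. apparent order in [partner] of the starting rate, round the charge of the Thursday's run (the rate where two percent of its starting material have turned into product)
2. apparent order in [starting material] of the starting rate, round the charge of the Thursday's run (the rate where two percent of its starting material have turned into product) (one fixed amount of product, the same in the runs compared)
3. the Tuesday's run starts with 0.300 M less of starting material and of partner than the Thursday's run, and with no product. Compared where both hold the same amount of starting material, once fifteen percent of what the Tuesday's run was charged with has turned into product, is the Tuesday's run faster, slower or alike (within a tenth)?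
4. product in the Friday's run at 34 min, as a share of the starting material charged

The balance comes first. By the overall equation, each unit of product takes one of starting material and one of partner. Monday's run, short of starting material, and Sunday's run, short of partner, read 0.502 M and 0.488 M at 17 min, against 0.500 M of starting material and 0.500 M of partner charged, as this balance asks. In Thursday's run the two charges are equal, so both are the limiting reagent, and one lack serves for both: the charge less [product]. That lack is 0.267 M at 12 min and 0.157 M at 17 min. The reckoning here takes the lack's fall per minute, the logarithm of the ratio of two lacks over the time between them, and supposes that it holds on through Friday's run.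

The given numbers don't weigh alike. Thursday's readings before 12 min don't enter this reckoning. The last lack enters as a plain factor, so a reading off by the scatter of 0.007 M moves the lack at 34 min by 4.46 % through that factor. The fall per minute enters through an exponential, and the same scatter in both readings makes it uncertain by 0.0103 min⁻¹. Over the 17.0 min still to go, that moves the final lack by 19.1 %, more than the last lack's own share, so the fall per minute is the number to know well.

That number, read from Thursday's run, is 0.106 min⁻¹. It brings the lack at 34 min to 0.0258 M, which puts Friday's product at 94.8 % of the charge.

The forecast gives 1.4 in partner, 0.4 in starting material, slower for Tuesday's run and 93 % for Friday's, this last below the 94.8 % reckoned here, and of the end of the curve it says “Monday and Sunday finish sharply, so the tail stays brisk”.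

The flask gives 1.7 in partner, 0.55 in starting material, slower for Tuesday's run and 92.3 % for Friday's, so Friday's lack at 34 min is 0.0384 M, more than the reckoned 0.0258 M.

    starting material + 2 partner → product + partner (0.3504 L² mol⁻² min⁻¹)
    2 starting material ⇌ idle substrate dimer, settled at all times (44.80 L mol⁻¹)
    starting material + partner + product → 2 product (8.280 L² mol⁻² min⁻¹)

From Thursday's reading at 17 min to Friday's value at 34 min, the lack fell on average by 0.0828 min⁻¹, less than the 0.106 min⁻¹ read from Thursday's run. Tuesday's run, with 0.200 M of each reagent, had turned a quarter of its charge at 33.3 min and half at 52.5 min. Its lack's fall between those times comes on average to 0.0211 min⁻¹, less than the 0.106 min⁻¹ read from Thursday's run.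

The runs are calculated for substances that don't exist; the scatter is artificial.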